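Readings and results are calculated with made-up constants; scatter was added.

4 questions stand on 3 flasks, and one ratio gives the line each answer is held against.

- the flask with the highest amount of target, in percent of the starting material charged ("all alike" if they lie within 1.5 percentage points) (Monday's / Sunday's / Wednesday's / all alike)
- final target, as a percentage of the starting material charged, in Monday's
- final target, as a percentage of the starting material charged, in Sunday's
- final target, as a percentage of the starting material charged, in Wednesday's

| flask | starting material | second substrate | free enzyme | temperature | remark | time |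
|---|---|---|---|---|---|---|
| winter | 0.025 M | 0.030 M | 29 µM | 35 °C | run made earlier |  |
| midnight | 0.038 M | 0.030 M | 29 µM | 50 °C | run made earlier |  |
| summer | 0.050 M | 0.030 M | 14 µM | 35 °C | run made earlier |  |
| Monday's | 0.050 M | 0.0300 M | 29 µM |  | at 40 °C until 4.0 h, from then on at 60 °C | 8.0 h |
| Sunday's | 0.050 M | 0.0300 M | 29 µM | 40 °C |  | 8.0 h |
| Wednesday's | 0.050 M | 0.0300 M | 29 µM | 60 °C |  | 8.0 h |

| run | time / h | target / % | starting material / % |
|---|---|---|---|
| winter | 1.00 | 24.2 | 66.2 |
| winter | 2.50 | 48.0 | 36.0 |
| winter | 3.00 | 54.0 | 32.4 |
| winter | 5.00 | 71.4 | 18.7 |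
| winter | 6.00 | 77.9 | 14.2 |
| winter | 8.00 | 86.4 | 8.8 |
| midnight | 0.250 | 16.4 | 72.7 |
| midnight | 0.833 | 42.9 | 39.6 |
| midnight | 1.50 | 56.9 | 24.2 |
| midnight | 2.00 | 61.3 | 18.8 |
| midnight | 3.00 | 68.1 | 18.0 |
| midnight | 4.00 | 70.4 | 13.3 |
| midnight | 5.00 | 73.3 | 11.7 |
| summer | 0.667 | 4.6 | 91.2 |
| summer | 2.00 | 15.7 | 77.2 |
| summer | 4.00 | 25.1 | 61.9 |
| summer | 6.00 | 33.7 | 50.0 |
| summer | 8.00 | 41.5 | 42.0 |

(standard deviation of a reading: 1 percentage point)

- a reading or a percentage of target counts all its forms, free or not
- a reading of starting material is of its free form alone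

1. Each target is taken to use one second substrate. Second substrate charged over starting material charged is then 60.0 % for Monday's, Sunday's and Wednesday's alike: this is the cap, the share of the charge that the limiting reagent allows.

2. A second way counts lifetimes. The summer run has the same charge ratio, and at its last reading 30.8 % of its second substrate is left. That gives a lifetime of 6.80 h, and the reading at 4.00 h gives 7.38 h, close enough to use one lifetime.

3. Sunday's holds 2.07 times the summer run's enzyme. Kept at the summer run's own 35 °C, that enzyme gives a lifetime of 3.28 h, and 2.44 such lifetimes fit into Sunday's 8.0 h. The cap gives the end and the count gives the time, so this is no independent check of the end: the count brings Sunday's to 54.8 %. Sunday's bath stands at 40 °C, though, and early target gain, midnight's first reading against winter's, is 4.12 times faster at 50 °C than at 35 °C, with their charges of starting material differing too. So 54.8 % is taken as the low side for Sunday's.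

4. On the midnight run the count cheats. Its cap is 78.9 %, and its reading at 0.833 h gives a lifetime of 1.06 h. That promises 78.2 % at 5.00 h, yet 73.3 % is read, a gap of 4.9 percentage points against a scatter of 1 point. The lifetime read there is 1.90 h, twice the early one. At 50 °C the lifetime stretches, so the count is not trusted for Wednesday's at 60 °C.

5. This reckoning commits to Sunday's first, between 54.8 % and the cap. Monday's comes next, with 42.3 % counted by the same lifetime up to its change of temperature upward, and Wednesday's last, short of the cap by an amount not reckoned here.

6. The forecast differs: Monday's highest, with 56 % there, 54 % for Sunday's and 52 % for Wednesday's. Its ground for Sunday's: “Sunday therefore corresponds to summer run for about 24 h”.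

7. The flasks give 55.6 % in Monday's, 59.5 % in Sunday's and 45.4 % in Wednesday's, so Sunday's holds the highest target.

    free enzyme → unfolded enzyme (k = 1.56 × 10⁻⁴ /min, Ea = 234 kJ/mol)
    starting material + free enzyme ⇌ first complex (K = 4.60 /M, k = 4690 /M/min, Ea = 52.0 kJ/mol, ΔH = −49.0 kJ/mol)
    first complex ⇌ loaded enzyme + first product (K = 0.130 M, k = 162 /min, Ea = 82.0 kJ/mol, ΔH = −24.0 kJ/mol)
    second substrate + loaded enzyme ⇌ second complex (K = 391 /M, k = 6520 /M/min, Ea = 44.0 kJ/mol, ΔH = 20.0 kJ/mol)
    second complex → free enzyme + target (k = 13.6 /min, Ea = 88.0 kJ/mol)
    crystals ⇌ target, rate k6*(cs6 - [target]) while solid is left; crystals form when [target] > cs6 (solubility = 8.70 mM, k = 0.0623 /min)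
    2 second complex → spent catalyst (k = 258 /M/min, Ea = 45.0 kJ/mol)
    starting material + first product ⇌ idle adduct, settled at all times (K = 46.6 /M, ΔH = 28.0 kJ/mol)
    (constants at 40 °C)

8. Sunday's stands 0.5 points under the cap, with 0.797 % of its second substrate left at 8.00 h. Wednesday's stops 15 points under it, with 24.3 % of its second substrate left and 94.6 % of the catalyst charged as unfolded enzyme. A neighbour of Sunday's charged with 0.085 M of starting material has a cap of 35.3 %. That flask gives 35.3 %, with 0 % of its second substrate left and 42.5 % of its starting material still standing.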